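The numbers in the tables come from a simulation with constants of no real substance, noise included.

Early times first: the alpha run makes E at about 6.24 mM/min, and the rest of the curve has to say what that speed depends on.

the same everywhere: Q 1.20 mM

| run | Z | X | E | time |
|---|---|---|---|---|
| alpha | 120 mM | 360 mM |  |  |
| theta | 72.0 mM | 312 mM |  |  |
| delta | 120 mM | 360 mM | 36.0 mM |  |
| eta | 360 mM | 1100 mM |  | 15 min |

| run | time / min | [E] / mM |
|---|---|---|
| alpha run | 0.85 | 5.3 |
| alpha run | 2.6 | 16.2 |
| alpha run | 4.9 | 29.0 |
| alpha run | 7.8 | 41.0 |
| alpha run | 11 | 54.3 |
| alpha run | 15 | 67.5 |
| theta run | 0.85 | 3.4 |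
| theta run | 2.6 | 9.3 |
| theta run | 4.9 | 17.1 |
| theta run | 7.8 | 25.3 |
| theta run | 11 | 33.6 |
| theta run | 15 | 41.0 |
| delta run | 0.85 | 40.8 |
| delta run | 2.6 | 51.7 |
| delta run | 4.9 | 63.9 |
| delta run | 7.8 | 77.1 |
| delta run | 11 | 90.8 |
| delta run | 15 | 103.0 |

(readings scatter by 0.4 mM)

- Overall: Z + X -> E, with Q as catalyst.
- Constant volume, constant temperature.
- What is held in complexes is read along with the free species.
- "The second partner" is X.

- the theta run starts with 48.0 mM less of Z and of X than the alpha run, and with no E. Compared where both hold the same amount of Z, once fifteen percent of what the theta run was charged with has turned into E, is the theta run faster, slower or alike (within a tenth)?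
- E in the eta run at 15 min, as a share of the Z charged

*Does E interfere?* Not visibly. The delta run has made 67.0 mM of new E at 15 min, the alpha run 67.5 mM.

*Does Q tire?* Compare the theta and alpha runs where both pass the Z asked about. Theta's rate there is 3.39 mM/min, alpha's 3.30 mM/min, so they are alike.

*What is the apparent first-order constant κ, defined as ln(Z charged/Z left)/t?* In the alpha run it is 0.0551 /min at 15 min. In the theta run it is 0.0562 /min.

*So the rate is first order in Z, and X doesn't matter?* That does not follow. X minus Z is 240 mM in alpha, 240 mM in theta and 240 mM in delta, so Z and X fall together along one line. Take the rate as proportional to [Z] to the power n times [X] to the power b. The slope seen along that line is n plus b times Z/X, and a steady κ puts that slope near one.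

*Solve the ends.* With b zero, n is one and the eta run repeats alpha's share, 56.3%. With b one, at alpha's charge, n is 0.667. I commit to b one, since X is a partner in the overall equation, though I have read no test between the two ends off these readings.

*What do you carry to the eta run?* The factor on κ is the ratio of X charged times the ratio of Z charged to the power n minus one. This gain 2.12 gives the eta run a share of 82.6% at 15 min, and I say alike for the comparison.

The forecast says alike and 55%, near the alpha run's own share, on these grounds: “The reaction is therefore first order in Z, with no visible dependence on X at these concentrations”.

The simulation gives alike and 85.6%.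

    2 Q ⇌ Q2, settled at all times (63600 /M)
    Q + Z + X → E + Q (3792 /M²/min)
    Q + Ja → Xi
    2 Z ⇌ Z2, settled at all times (6.050 /M)

Read back from the eta run's share, the gain is 2.34, against my 2.12. For the theta run the gain is 1.03, which turns alpha's half time of 12.6 min into 12.3 min; the theta run takes 12.4 min. The apparent order in Z early in the alpha run stands below one through the pairing of Z into Z2, at 0.71 against 1.0 without it, and the same pairing is the main reason for the eta run's shortfall from full conversion: without it, that run reaches 96.8% instead of 85.6%.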